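To run this flask as charged or to change its charge, the first figure needed is how much electrophile its nucleophile and solid base can pay for.

electrophile 0.10 M; nucleophile 0.0950 M; solid base 0.120 M; time 5.0 d

- part of the electrophile that has reacted at 5.0 d
- share of the unused nucleophile that is free and not bound as protonated nucleophile, at 5.0 d

- what is said of acid set free includes idle adduct
- solid base is a solid; its amount is given per volume of the solution
- at the start none of the solid base is in solution
- run time (flask): 5.0 d

    electrophile + nucleophile → acid set free + target (k1 = 0.081 /M/min)
    nucleophile + acid set free ⇌ protonated nucleophile, settled at all times (K2 = 25000 /M)
    acid set free + free base ⇌ idle adduct, settled at all times (K3 = 9.8 /M)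
    free base + target → over-reaction product (k4 = 0.030 /M/min)
    solid base ⇌ free base, rate k5*(cs5 - [free base]) while solid is left; crystals form when [free base] > cs5 (cs5 = 0.070 M, k5 = 0.0015 /min)
    acid set free + free base ⇌ salt of the base (K6 = 15000 /M, k6 = 0.68 /M/min)

By hand, before any run: each electrophile that reacts spends one nucleophile, so the nucleophile, the limiting reagent, caps c at 95.0%. Each reaction also frees one acid. If that acid takes a second nucleophile and no base helps, c stops at 47.5%, a first bound from below.

The solid base lifts that bound, but a target that over-reacts takes a base too. If every target over-reacts and every acid is bound, each electrophile costs 3 units of nucleophile and base together. Counting both charges as paid out in this way, c comes to 71.7%: the stall share, nucleophile plus base charged over 3 times the electrophile charged. The time looks sufficient, since the half-life of the electrophile by step 1 alone at the charged amounts, 0.063 d, and the quickest possible dissolving of the solid base, 0.794 d, are both shorter than 5.0 d. The bracket for c therefore runs from 71.7% to 95.0%; the hand gives fr no number.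

The forecast gives c as 70% and fr as 0.8%, holding that “the over-reaction with the target eats enough dissolved base that the base runs nearly out”. Its c lies 1.7 percentage points below the stall share, just outside the bracket.

The simulation gives c as 74.7%, inside the bracket, and fr as 1.60%; both forecast values hold within their margins.

Each step taken net, at 0.579 d this flask makes target at 0.282 of the rate at which it is used up, and at 5.00 d it makes target 1.56 times as fast as it is used up. By then over-reaction product holds 66.1% of the electrophile charged and target 8.54%. Here c stands 3 points above the stall share, a third of the target and free acid present, less free base and nucleophile, all in fractions of the electrophile charged. In the neighbour flask with 0.40 M of electrophile, the stall share is 17.9% and c is 21.7%.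

(The constants used here come from no measurement; the rest is arithmetic.)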